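**Plan**
- Retrosynthesis: the C5 phenol is masked as a benzyl ether, the C2–CH3 bond is cut back to the lactone carbonyl (via the lactol acetate), and O1 is then excised from the pyranone. Without O1 the atoms C2, C3, C4, C4a and C8a form the five-membered ring of a 1-indanone, with C2 as the ketone carbon and C4 as its β-carbon; this is what allows O1 to be inserted afterwards.
- The C4–C1' (naphthyl) bond is cut next as a 1,4-addition to an indenone, leading back to 4-hydroxy-1-indanone and 1,8-dimethoxynaphthalene.
- Forward: both carbocycles are bought and the naphthalene is joined to the indenone β-carbon. Oxygen insertion then expands the cyclopentanone to the six-membered lactone (the only ring formed), the lactone carbonyl becomes CH–CH3, and the benzyl group is removed.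
- Stereochemistry: C4 (S) comes from the (S)-BINAP–rhodium catalyst in the conjugate addition. C2 (R) comes from substrate control, methyl entering the C2 oxocarbenium ion anti to the C4 naphthyl group (2,4-trans).

Key step: step 6

Remark: lactol 12 and acetate 13 are carried as mixtures of C2 epimers because both ionise to the same oxocarbenium ion in step 9; the facial sense of the (S)-BINAP catalyst on the indenone is assumed to follow that on cyclopent-2-enone.

**Step 1**
Reactants: 1 1,8-dimethoxynaphthalene
Product: 2 1-bromo-4,5-dimethoxynaphthalene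
Conditions: NBS (1.0 equiv), MeCN, 0 °C to rt
Reagents that add atoms: N-bromosuccinimide, O=C1CCC(=O)N1Br
Why: Electrophilic aromatic bromination; C4, para to a methoxy group, is the most nucleophilic position of 1,8-dimethoxynaphthalene, so one equivalent of NBS should stop at the 4-monobromide.

**Step 2**
Reactants: 2 1-bromo-4,5-dimethoxynaphthalene
Product: 5 (4,5-dimethoxynaphthalen-1-yl)boronic acid, via aryllithium 3 (not isolated), via lithium arylborate 4 (not isolated)
Conditions: n-BuLi, THF, −78 °C; B(OiPr)3, −78 °C to rt; 1 M HCl, 0 °C (brief)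
Reagents that add atoms: triisopropyl borate, CC(C)OB(OC(C)C)OC(C)C; water, O
Why: Bromine–lithium exchange, borate trapping of the aryllithium and hydrolysis is the standard route to arylboronic acids, and a short cold acidic work-up should limit protodeboronation of the electron-rich product.

**Step 3**
Reactants: 6 4-hydroxy-2,3-dihydro-1H-inden-1-one; 7 benzyl bromide
Product: 8 4-(benzyloxy)-2,3-dihydro-1H-inden-1-one
Conditions: K2CO3, DMF, rt
Reagents that add atoms: none
Why: Williamson ether synthesis on the phenoxide; the benzyl ether should survive all later steps and is removed last by hydrogenolysis.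

**Step 4**
Reactants: 8 4-(benzyloxy)-2,3-dihydro-1H-inden-1-one
Product: 9 4-(benzyloxy)-1H-inden-1-one
Conditions: IBX, 4-methoxypyridine N-oxide, DMSO, rt
Reagents that add atoms: none
Why: IBX α,β-dehydrogenation of a ketone through its enol, used with the N-oxide ligand so that it runs at room temperature; this should spare the benzylic O–CH2 group and limit self-condensation of the indenone, which is filtered through silica and used at once.

**Step 5**
Reactants: 9 4-(benzyloxy)-1H-inden-1-one; 5 (4,5-dimethoxynaphthalen-1-yl)boronic acid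
Product: 10 (3S)-4-(benzyloxy)-3-(4,5-dimethoxynaphthalen-1-yl)-2,3-dihydro-1H-inden-1-one
Conditions: [Rh(OH)((S)-binap)]2 (3 mol% Rh), 5 (2 equiv), dioxane–H2O 10:1, 35 °C
Reagents that add atoms: none
Why: Hayashi–Miyaura rhodium-catalysed asymmetric 1,4-addition, in which a naphthyl–Rh(I)–BINAP species inserts the C2=C3 bond and water protonates the oxa-π-allyl rhodium, run base-free to protect the indenone; the C3 centre is set by the ligand, (S)-BINAP being the antipode that gives (S)-3-arylcyclopentanones from cyclopent-2-enone and, by the same facial approach, the 3S indanone here.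

**Step 6**
Reactants: 10 (3S)-4-(benzyloxy)-3-(4,5-dimethoxynaphthalen-1-yl)-2,3-dihydro-1H-inden-1-one
Product: 11 (4S)-5-(benzyloxy)-4-(4,5-dimethoxynaphthalen-1-yl)-3,4-dihydro-2H-chromen-2-one
Conditions: mCPBA, Na2HPO4, CH2Cl2, 0 °C to rt, dark
Reagents that add atoms: 3-chloroperbenzoic acid, O=C(OO)c1cccc(Cl)c1
Why: Baeyer–Villiger oxidation: the peracid adds to the C1 carbonyl of 10 to give the Criegee adduct, and the ring-fusion aryl carbon C7a shifts from C1 to the proximal peroxide oxygen as 3-chlorobenzoate leaves, so the C1–C7a bond is replaced by the C8a–O1 and O1–C2 bonds of 11. The closest known reaction type is the peracid oxidation of 3-aryl-1-indanones to 4-aryl-3,4-dihydrocoumarins. The six-membered pyranone is not closed from an open chain but arises by one-atom ring expansion of the five-membered ketone, the migrating carbon staying bonded to the ring throughout. No stereocentre is formed, and C3 of 10 becomes C4 of 11 unchanged because it takes no part in the migration. Regioselectivity (C7a over the C2 methylene) should follow from the higher migratory aptitude of an aryl carbon over a primary alkyl carbon, the normal course for 1-indanones. Chemoselectivity for the ketone over the dimethoxynaphthalene rests on the phosphate buffer, low temperature and absence of strong acid, conditions under which peracids convert carbonyl groups attached to dimethoxynaphthalenes without oxidising the ring.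

**Step 7**
Reactants: 11 (4S)-5-(benzyloxy)-4-(4,5-dimethoxynaphthalen-1-yl)-3,4-dihydro-2H-chromen-2-one
Product: 12 (4S)-5-(benzyloxy)-4-(4,5-dimethoxynaphthalen-1-yl)-3,4-dihydro-2H-chromen-2-ol (both C2 epimers)
Conditions: DIBAL-H, CH2Cl2, −78 °C; aq. Rochelle salt
Reagents that add atoms: none
Why: Partial reduction of a lactone with DIBAL-H stops at the aluminium hemiacetal at −78 °C and gives the lactol on work-up, a standard transformation of 3,4-dihydrocoumarins; C2 forms as both epimers, which does not matter because C2 is ionised in step 9.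

**Step 8**
Reactants: 12 (4S)-5-(benzyloxy)-4-(4,5-dimethoxynaphthalen-1-yl)-3,4-dihydro-2H-chromen-2-ol
Product: 13 (4S)-5-(benzyloxy)-4-(4,5-dimethoxynaphthalen-1-yl)-3,4-dihydro-2H-chromen-2-yl acetate (both C2 epimers)
Conditions: Ac2O, pyridine, DMAP (cat.), CH2Cl2, 0 °C to rt
Reagents that add atoms: acetic anhydride, CC(=O)OC(C)=O
Why: DMAP-catalysed O-acetylation; 2-chromanols exist mainly in the closed lactol form, so the anomeric acetate is expected in preference to the aryl acetate of the open hydroxy aldehyde.

**Step 9**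
Reactants: 13 (4S)-5-(benzyloxy)-4-(4,5-dimethoxynaphthalen-1-yl)-3,4-dihydro-2H-chromen-2-yl acetate
Product: 14 (2R,4S)-5-(benzyloxy)-4-(4,5-dimethoxynaphthalen-1-yl)-2-methyl-3,4-dihydro-2H-chromene
Conditions: AlMe3 (3 equiv), CH2Cl2, −78 to 0 °C
Reagents that add atoms: trimethylaluminium, C[Al](C)C
Why: Lewis acid-mediated substitution of a lactol acetate by an organoaluminium reagent: AlMe3 ionises the acetate to the C2 oxocarbenium ion and the aluminate transfers methyl within the ion pair; the C4 naphthyl group, held pseudoaxial by peri strain with the C5 benzyloxy group, shields its own face of C2, so methyl should enter anti to it and give the 2,4-trans (2R) product.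

**Step 10**
Reactants: 14 (2R,4S)-5-(benzyloxy)-4-(4,5-dimethoxynaphthalen-1-yl)-2-methyl-3,4-dihydro-2H-chromene
Product: 15 (2R,4S)-4-(4,5-dimethoxynaphthalen-1-yl)-2-methyl-3,4-dihydro-2H-chromen-5-ol (cladonaphchrom A)
Conditions: H2 (1 atm), 10% Pd/C, EtOAc–MeOH, rt
Reagents that add atoms: none
Why: Catalytic hydrogenolysis of a benzyl aryl ether; the ring O1–C2 bond is not benzylic and C4 carries only C–C and C–H bonds, so only the benzyl group should be lost and neither stereocentre is touched.

**Compound list**
1 | 1,8-dimethoxynaphthalene | COc1cccc2cccc(OC)c12 | starting material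
2 | 1-bromo-4,5-dimethoxynaphthalene | COc1cccc2c(Br)ccc(OC)c12 | intermediate
3 | (4,5-dimethoxynaphthalen-1-yl)lithium | COc1cccc2c([Li])ccc(OC)c12 | intermediate
4 | lithium (4,5-dimethoxynaphthalen-1-yl)tri(propan-2-yloxy)borate | COc1cccc2c([B-](OC(C)C)(OC(C)C)OC(C)C)ccc(OC)c12.[Li+] | intermediate
5 | (4,5-dimethoxynaphthalen-1-yl)boronic acid | COc1cccc2c(B(O)O)ccc(OC)c12 | intermediate
6 | 4-hydroxy-2,3-dihydro-1H-inden-1-one | O=C1CCc2c(O)cccc21 | starting material
7 | benzyl bromide | BrCc1ccccc1 | starting material
8 | 4-(benzyloxy)-2,3-dihydro-1H-inden-1-one | O=C1CCc2c(OCc3ccccc3)cccc21 | intermediate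
9 | 4-(benzyloxy)-1H-inden-1-one | O=C1C=Cc2c(OCc3ccccc3)cccc21 | intermediate
10 | (3S)-4-(benzyloxy)-3-(4,5-dimethoxynaphthalen-1-yl)-2,3-dihydro-1H-inden-1-one | COc1cccc2c([C@@H]3CC(=O)c4cccc(OCc5ccccc5)c43)ccc(OC)c12 | intermediate
11 | (4S)-5-(benzyloxy)-4-(4,5-dimethoxynaphthalen-1-yl)-3,4-dihydro-2H-chromen-2-one | COc1cccc2c([C@@H]3CC(=O)Oc4cccc(OCc5ccccc5)c43)ccc(OC)c12 | intermediate
12 | (4S)-5-(benzyloxy)-4-(4,5-dimethoxynaphthalen-1-yl)-3,4-dihydro-2H-chromen-2-ol, both C2 epimers | COc1cccc2c([C@@H]3CC(O)Oc4cccc(OCc5ccccc5)c43)ccc(OC)c12 | intermediate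
13 | (4S)-5-(benzyloxy)-4-(4,5-dimethoxynaphthalen-1-yl)-3,4-dihydro-2H-chromen-2-yl acetate, both C2 epimers | COc1cccc2c([C@@H]3CC(OC(C)=O)Oc4cccc(OCc5ccccc5)c43)ccc(OC)c12 | intermediate
14 | (2R,4S)-5-(benzyloxy)-4-(4,5-dimethoxynaphthalen-1-yl)-2-methyl-3,4-dihydro-2H-chromene | COc1cccc2c([C@@H]3C[C@@H](C)Oc4cccc(OCc5ccccc5)c43)ccc(OC)c12 | intermediate
15 | (2R,4S)-4-(4,5-dimethoxynaphthalen-1-yl)-2-methyl-3,4-dihydro-2H-chromen-5-ol (cladonaphchrom A) | COc1cccc2c([C@@H]3C[C@@H](C)Oc4cccc(O)c43)ccc(OC)c12 | target

**Step count**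
Total: 10 steps. Longest linear sequence: 8 steps (steps 3, 4, 5–10 from 6; equally steps 1, 2, 5–10 from 1).

**Steps most likely to fail**

Step 6. Oxygen insertion into the conjugated aryl ketone may be slow under buffered, acid-free conditions, so that electrophilic oxidation of the dimethoxynaphthalene ring by the peracid overtakes it. Fallback: the lactone is made without any oxidant. Commercial 5-hydroxycoumarin is benzylated with 7 (K2CO3, DMF) to 5-(benzyloxy)-2H-chromen-2-one F1. Boronic acid 5 is then added across its C3=C4 bond by rhodium-catalysed asymmetric 1,4-addition to a coumarin (Rh(acac)(C2H4)2, (S)-SEGPHOS as the antipode expected to give the 4S product, dioxane–H2O, 60 °C). This sets out from 5 and 7 and rejoins the route at 11.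

Step 9. Methyl transfer may show poor facial selectivity; the cation may also lose H3 to give the 4H-chromene, or be captured intramolecularly by the nucleophilic peri carbon C8' of the naphthalene. Fallback: the methyl group and the C2 configuration are introduced separately under reagent control, starting from 11. Aminolysis with MeNHOMe·HCl/AlMe3 (CH2Cl2) opens the lactone to the Weinreb amide (3S)-3-[2-(benzyloxy)-6-hydroxyphenyl]-3-(4,5-dimethoxynaphthalen-1-yl)-N-methoxy-N-methylpropanamide F2. Excess MeMgBr (THF, 0 °C) gives the methyl ketone (4S)-4-[2-(benzyloxy)-6-hydroxyphenyl]-4-(4,5-dimethoxynaphthalen-1-yl)butan-2-one F3. Corey–Bakshi–Shibata reduction with (R)-Me-CBS/BH3·SMe2 should give the carbinol (2S,4S)-4-[2-(benzyloxy)-6-hydroxyphenyl]-4-(4,5-dimethoxynaphthalen-1-yl)butan-2-ol F4. Mitsunobu etherification (PPh3, DIAD, THF) then closes the O1–C2 bond with inversion and rejoins the route at 14.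

Step 5. The labile indenone may polymerise, or the electron-rich boronic acid may protodeboronate, faster than insertion at the peri-hindered C3; enantioface selection may also be low or opposite to that assumed. Fallback: the indanone is built by an asymmetric intramolecular reductive Heck reaction, which avoids the indenone of step 4 altogether.
- Vilsmeier–Haack formylation of 1 (POCl3, DMF) gives 4,5-dimethoxynaphthalene-1-carbaldehyde F5.
- Commercial 2',3'-dihydroxyacetophenone is benzylated at O3 through its dianion (NaH 2 equiv, then 7) to 1-[3-(benzyloxy)-2-hydroxyphenyl]ethan-1-one F6.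
- Claisen–Schmidt condensation of F5 and F6 (KOH, EtOH) gives the chalcone (2E)-1-[3-(benzyloxy)-2-hydroxyphenyl]-3-(4,5-dimethoxynaphthalen-1-yl)prop-2-en-1-one F7.
- Tf2O/pyridine converts it to the aryl triflate 2-(benzyloxy)-6-[(2E)-3-(4,5-dimethoxynaphthalen-1-yl)prop-2-enoyl]phenyl trifluoromethanesulfonate F8.
- Pd(OAc)2 with a MeO-BIPHEP-type ligand (the antipode that gives the 3S ketone), proton sponge, DMF, 80 °C closes the C3–C3a bond.

This sets out from 1 and 7 and rejoins the route at 10.

**Further compounds**
F1 | step 6 | 5-(benzyloxy)-2H-chromen-2-one | O=C1C=Cc2c(OCc3ccccc3)cccc2O1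
F2 | step 9 | (3S)-3-[2-(benzyloxy)-6-hydroxyphenyl]-3-(4,5-dimethoxynaphthalen-1-yl)-N-methoxy-N-methylpropanamide | COc1cccc2c([C@H](CC(=O)N(C)OC)c3c(O)cccc3OCc3ccccc3)ccc(OC)c12
F3 | step 9 | (4S)-4-[2-(benzyloxy)-6-hydroxyphenyl]-4-(4,5-dimethoxynaphthalen-1-yl)butan-2-one | COc1cccc2c([C@H](CC(C)=O)c3c(O)cccc3OCc3ccccc3)ccc(OC)c12
F4 | step 9 | (2S,4S)-4-[2-(benzyloxy)-6-hydroxyphenyl]-4-(4,5-dimethoxynaphthalen-1-yl)butan-2-ol | COc1cccc2c([C@H](C[C@H](C)O)c3c(O)cccc3OCc3ccccc3)ccc(OC)c12
F5 | step 5 | 4,5-dimethoxynaphthalene-1-carbaldehyde | COc1cccc2c(C=O)ccc(OC)c12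
F6 | step 5 | 1-[3-(benzyloxy)-2-hydroxyphenyl]ethan-1-one | CC(=O)c1cccc(OCc2ccccc2)c1O
F7 | step 5 | (2E)-1-[3-(benzyloxy)-2-hydroxyphenyl]-3-(4,5-dimethoxynaphthalen-1-yl)prop-2-en-1-one | COc1cccc2c(/C=C/C(=O)c3cccc(OCc4ccccc4)c3O)ccc(OC)c12
F8 | step 5 | 2-(benzyloxy)-6-[(2E)-3-(4,5-dimethoxynaphthalen-1-yl)prop-2-enoyl]phenyl trifluoromethanesulfonate | COc1cccc2c(/C=C/C(=O)c3cccc(OCc4ccccc4)c3OS(=O)(=O)C(F)(F)F)ccc(OC)c12
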